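**Strategy.** The 1,2-dioxane is read as a dioxygen adduct of an acyclic diene. Atom labels: C1 lactone carbonyl, C2 its α-CH2, C3 the peroxy CH, C4 the methyl-bearing carbon on the lactone oxygen, C5 the ring CH2, C6 the peroxy carbon carrying methyl and hexadecyl. Because the O–O bridge spans C3 and C6, singlet oxygen is added across C3=C4–C5=C6 of methyl (3E,5E)-4,6-dimethyldocosa-3,5-dienoate. This closes the six-membered peroxide ring, sets the C3 and C6 carbon substituents cis, and leaves the C4=C5 alkene on which the γ-lactone is closed. Two zirconium-catalysed methylaluminations build the diene; an enzymatic resolution supplies the enantiomer.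

Key step: step 5

Assumption: 14 is racemic and is named as its needed (3S,6R) enantiomer; the enantiopreference of a lipase cannot be predicted, so step 6 is written for an enzyme found by screening to hydrolyse the (3S,6R) ester faster.

Step 1
Reactants: 1 octadec-1-yne; 2 trimethylaluminium
Product: 4 (E)-1-iodo-2-methyloctadec-1-ene, via alkenylalane 3 (not isolated)
Conditions: Me3Al (2 equiv), Cp2ZrCl2 (0.25 equiv), CH2Cl2, 0 → 23 °C; then I2, THF, −30 → 0 °C
Reagents that add atoms: trimethylaluminium (2), C[Al](C)C; iodine, II
Why: Zirconium-catalysed methylalumination (Negishi carboalumination) adds methyl and aluminium syn across the terminal alkyne with methyl on the internal carbon, and iodinolysis of the C–Al bond of 3 proceeds with retention, so the future C5=C6 alkene should form as the E isomer.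

Step 2
Reactants: 4 (E)-1-iodo-2-methyloctadec-1-ene; 5 ethynylmagnesium bromide
Product: 7 (E)-4-methylicos-3-en-1-yne, via ethynylzinc bromide 6 (not isolated)
Conditions: HC≡CMgBr, ZnBr2, THF, 0 °C; then 4, Pd(PPh3)4 (3 mol %), THF, 23 °C
Reagents that add atoms: ethynylmagnesium bromide (5), C#C[Mg]Br
Why: Negishi alkynylation: zerovalent palladium inserts into the C–I bond with retention and the ethynyl group is transferred from zinc, which should give the terminal enyne directly with the alkene geometry unchanged and no stereocentre formed.

Step 3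
Reactants: 7 (E)-4-methylicos-3-en-1-yne; 2 trimethylaluminium
Product: 9 (1E,3E)-1-iodo-2,4-dimethylicosa-1,3-diene, via dienylalane 8 (not isolated)
Conditions: Me3Al (2 equiv), Cp2ZrCl2 (0.25 equiv), CH2Cl2, 0 → 23 °C; then I2, THF, −30 → 0 °C
Reagents that add atoms: trimethylaluminium (2), C[Al](C)C; iodine, II
Why: A second Negishi carboalumination, on the terminal alkyne of a conjugated enyne as in iterative polyene synthesis, places the C4 methyl group and aluminium syn, and iodinolysis of 8 with retention should deliver the dienyl iodide with both trisubstituted E alkenes of the precursor in place.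

Step 4
Reactants: 9 (1E,3E)-1-iodo-2,4-dimethylicosa-1,3-diene; 10 methyl bromoacetate
Product: 12 methyl (3E,5E)-4,6-dimethyldocosa-3,5-dienoate, via Reformatsky reagent 11 (not isolated)
Conditions: Zn dust (TMSCl-activated), BrCH2CO2Me, THF, 40 °C; then 9, Pd(dba)2 (3 mol %), P(t-Bu)3 (3 mol %), THF, 23 °C, dark
Reagents that add atoms: methyl bromoacetate (10), COC(=O)CBr
Why: Palladium-catalysed cross-coupling of an alkenyl iodide with a zinc ester enolate (Reformatsky–Negishi coupling) forms the C2–C3 bond with retention of the dienyl geometry under near-neutral conditions, so the skipped β,γ-unsaturated ester should not move into conjugation.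

Step 5
Reactants: 12 methyl (3E,5E)-4,6-dimethyldocosa-3,5-dienoate; 13 dioxygen
Product: 14 methyl 2-[(3S,6R)-6-hexadecyl-4,6-dimethyl-3,6-dihydro-1,2-dioxin-3-yl]acetate (racemate; needed enantiomer named)
Conditions: O2 (1 atm), 5,10,15,20-tetraphenylporphyrin (1 mol %), visible light (white LED), CH2Cl2, −30 °C
Reagents that add atoms: dioxygen (13), O=O
Why: Energy transfer from photoexcited tetraphenylporphyrin converts O2 into singlet oxygen, which acts as a two-atom dienophile and adds to the s-cis C3=C4–C5=C6 unit of 12 in a concerted suprafacial [4+2] cycloaddition; the closest known reaction type is the singlet-oxygen hetero-Diels–Alder reaction of acyclic 1,3-dienes to 3,6-dihydro-1,2-dioxines. The six-membered peroxide ring is closed by the cycloaddition itself, the C3–O and C6–O bonds forming in one pericyclic event on one face of the diene. C3 and C6 arise together and their relative configuration is fixed by the (3E,5E) geometry: the two outward-pointing groups, the C2 ester arm and the hexadecyl chain, must finish cis on the ring, while the two diene faces are enantiotopic, so 14 is racemic. The step needs [4+2] selectivity over the ene reaction (allylic hydrogens at C2, at both methyl groups and at C7) and over [2+2] addition; the C4 methyl group helps by destabilising the s-trans rotamer through allylic 1,3-strain with the inward C6 methyl group, and the four alkyl substituents make the diene electron-rich enough to react at −30 °C in an aprotic solvent. The C4=C5 alkene left in 14 carries two allylic C–O bonds and is far less reactive towards singlet oxygen, so over-oxidation should be limited by stopping at full conversion of 12.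

Step 6
Reactants: 14 methyl 2-[(3S,6R)-6-hexadecyl-4,6-dimethyl-3,6-dihydro-1,2-dioxin-3-yl]acetate (racemate)
Product: 15 2-[(3S,6R)-6-hexadecyl-4,6-dimethyl-3,6-dihydro-1,2-dioxin-3-yl]acetic acid
Conditions: Burkholderia cepacia lipase (immobilised), phosphate buffer pH 7.0 / MTBE, 30 °C, pH-stat, stopped below half conversion
Reagents that add atoms: water, O
Why: Enzymatic kinetic resolution by lipase-catalysed ester hydrolysis: the chiral acyl pocket distinguishes the enantiomers at C3, which lies β to the ester carbonyl, so only the (3S,6R) ester should be cleaved; the neutral buffer avoids Kornblum–DeLaMare cleavage and β-elimination of the base-sensitive peroxy ester, no stereocentre is formed, and the unreacted (3R,6S) ester is removed by chromatography.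

Step 7
Reactants: 15 2-[(3S,6R)-6-hexadecyl-4,6-dimethyl-3,6-dihydro-1,2-dioxin-3-yl]acetic acid
Product: 16 (3R,4S,4aR,7aS)-3-hexadecyl-4-iodo-3,4a-dimethyltetrahydro-3H-furo[3,2-c][1,2]dioxin-6(4H)-one (iodine on C5 in the chain labels)
Conditions: I2 (3 equiv), KI, NaHCO3, THF–H2O, 0 °C, dark
Reagents that add atoms: iodine, II
Why: Iodolactonisation: the iodonium ion on C4=C5 is opened at the tertiary C4 by the carboxylate held on C3 (5-exo, Markovnikov), which can only reach the face it sits on, so the new C4 stereocentre should carry the lactone oxygen cis to the C2 arm (cis-fused bicycle) with iodine anti on C5, and bicarbonate is too weak a base to harm the peroxide.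

Step 8
Reactants: 16 iodolactone
Product: 17 (3R,4aS,7aS)-3-hexadecyl-3,4a-dimethyltetrahydro-3H-furo[3,2-c][1,2]dioxin-6(4H)-one (target; 3S,4S,6R in the chain labels)
Conditions: Bu3SnH (3 equiv, 0.5 M), Et3B (0.2 equiv), air, toluene, 0 °C
Reagents that add atoms: none
Why: Tin hydride radical-chain dehalogenation: Bu3Sn• abstracts iodine and the secondary C5 radical is capped by hydrogen transfer from concentrated Bu3SnH at 0 °C faster than it can attack the neighbouring O–O bond, so C5 becomes the ring CH2 and the stereocentres at C3, C4 and C6 are untouched.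

**Compound list**

1 | octadec-1-yne | CCCCCCCCCCCCCCCCC#C | starting material
2 | trimethylaluminium | C[Al](C)C | starting material
3 | dimethyl[(E)-2-methyloctadec-1-en-1-yl]alumane | CCCCCCCCCCCCCCCC/C(C)=C/[Al](C)C | intermediate (not isolated)
4 | (E)-1-iodo-2-methyloctadec-1-ene | CCCCCCCCCCCCCCCC/C(C)=C/I | intermediate
5 | ethynylmagnesium bromide | C#C[Mg]Br | starting material
6 | ethynylzinc bromide | C#C[Zn]Br | intermediate (not isolated)
7 | (E)-4-methylicos-3-en-1-yne | CCCCCCCCCCCCCCCC/C(C)=C/C#C | intermediate
8 | dimethyl[(1E,3E)-2,4-dimethylicosa-1,3-dien-1-yl]alumane | CCCCCCCCCCCCCCCC/C(C)=C/C(C)=C/[Al](C)C | intermediate (not isolated)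
9 | (1E,3E)-1-iodo-2,4-dimethylicosa-1,3-diene | CCCCCCCCCCCCCCCC/C(C)=C/C(C)=C/I | intermediate
10 | methyl bromoacetate | COC(=O)CBr | starting material
11 | (2-methoxy-2-oxoethyl)zinc bromide (Reformatsky reagent) | COC(=O)C[Zn]Br | intermediate (not isolated)
12 | methyl (3E,5E)-4,6-dimethyldocosa-3,5-dienoate | CCCCCCCCCCCCCCCC/C(C)=C/C(C)=C/CC(=O)OC | intermediate
13 | dioxygen | O=O | starting material
14 | methyl 2-[(3S,6R)-6-hexadecyl-4,6-dimethyl-3,6-dihydro-1,2-dioxin-3-yl]acetate (racemate; needed enantiomer drawn) | CCCCCCCCCCCCCCCC[C@]1(C)C=C(C)[C@H](CC(=O)OC)OO1 | intermediate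
15 | 2-[(3S,6R)-6-hexadecyl-4,6-dimethyl-3,6-dihydro-1,2-dioxin-3-yl]acetic acid | CCCCCCCCCCCCCCCC[C@]1(C)C=C(C)[C@H](CC(=O)O)OO1 | intermediate
16 | (3R,4S,4aR,7aS)-3-hexadecyl-4-iodo-3,4a-dimethyltetrahydro-3H-furo[3,2-c][1,2]dioxin-6(4H)-one | CCCCCCCCCCCCCCCC[C@]1(C)[C@@H](I)[C@]2(C)OC(=O)C[C@@H]2OO1 | intermediate
17 | (3R,4aS,7aS)-3-hexadecyl-3,4a-dimethyltetrahydro-3H-furo[3,2-c][1,2]dioxin-6(4H)-one | CCCCCCCCCCCCCCCC[C@]1(C)C[C@]2(C)OC(=O)C[C@@H]2OO1 | target

**Step count.** Total: 8 steps. Longest linear sequence: 8 steps, from octadec-1-yne (1) to 17.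

**Steps most likely to fail**

1. Step 5. The ene reaction at the allylic hydrogens and [2+2] addition may outrun the cycloaddition, because the inward C6 methyl group hinders the planar s-cis geometry. The fallback sets out from 12 and returns at 14 without singlet oxygen. It is a cation-radical chain oxygenation with ground-state O2, catalysed by (4-BrC6H4)3N·SbCl6 in CH2Cl2 at −78 °C. The diene radical cation takes up triplet oxygen stepwise and has no ene channel. The stepwise path gives up stereospecificity, so the trans isomer methyl 2-[(3R*,6R*)-6-hexadecyl-4,6-dimethyl-3,6-dihydro-1,2-dioxin-3-yl]acetate F1 would form beside 14 and be removed by chromatography. The route resumes at 14.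

2. Step 6. Discrimination between the enantiomers may be poor, or the enzyme may prefer the (3R,6S) ester. The fallback sets out from 14 and returns at 15. Preparative chromatography on a chiral stationary phase (amylose tris(3,5-dimethylphenylcarbamate)) would give the single enantiomer methyl 2-[(3S,6R)-6-hexadecyl-4,6-dimethyl-3,6-dihydro-1,2-dioxin-3-yl]acetate F2. Unselective, near-neutral hydrolysis with Me3SnOH in 1,2-dichloroethane at 60 °C would then give 15.

3. Step 4. Transfer of the ester enolate from zinc to palladium may be slow, or the C3=C4 alkene may migrate into conjugation with the ester. The fallback sets out from 7 and returns at 12. Carboalumination as in step 3 gives alane 8, and n-BuLi converts it into lithium butyl[(1E,3E)-2,4-dimethylicosa-1,3-dien-1-yl]dimethylaluminate F3. Opening of oxirane by F3 gives (3E,5E)-4,6-dimethyldocosa-3,5-dien-1-ol F4. Oxidation with CrO3/H2SO4 in acetone at 0 °C gives (3E,5E)-4,6-dimethyldocosa-3,5-dienoic acid F5. Esterification with TMSCHN2 in MeOH–toluene returns to 12.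

**Further compounds**

F1 | step 5 | methyl 2-[(3R*,6R*)-6-hexadecyl-4,6-dimethyl-3,6-dihydro-1,2-dioxin-3-yl]acetate (racemic trans isomer; 3R,6R enantiomer drawn) | CCCCCCCCCCCCCCCC[C@]1(C)C=C(C)[C@@H](CC(=O)OC)OO1
F2 | step 6 | methyl 2-[(3S,6R)-6-hexadecyl-4,6-dimethyl-3,6-dihydro-1,2-dioxin-3-yl]acetate (single enantiomer) | CCCCCCCCCCCCCCCC[C@]1(C)C=C(C)[C@H](CC(=O)OC)OO1
F3 | step 4 | lithium butyl[(1E,3E)-2,4-dimethylicosa-1,3-dien-1-yl]dimethylaluminate | CCCCCCCCCCCCCCCC/C(C)=C/C(C)=C/[Al-](C)(C)CCCC.[Li+]
F4 | step 4 | (3E,5E)-4,6-dimethyldocosa-3,5-dien-1-ol | CCCCCCCCCCCCCCCC/C(C)=C/C(C)=C/CCO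
F5 | step 4 | (3E,5E)-4,6-dimethyldocosa-3,5-dienoic acid | CCCCCCCCCCCCCCCC/C(C)=C/C(C)=C/CC(=O)O
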